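## Remarks on the chemistry (assumptions)

- Oleuropein (16), the commercial olive-leaf secoiridoid glucoside, is taken as a purchasable starting material. The Grignard reagent of step 1 is bought as a solution or made beforehand from commercial (chloromethyl)dimethylphenylsilane and magnesium.
- The target is drawn as the open tetra-aldehyde; in solution it may equilibrate with hydrates and with hemiacetals of its two free hydroxyls.
- Locants: ring carbons of the core are C1′–C5′. The acyl units carry secoiridoid locants: ester C7, CH2 C6, stereocentre C5, arm CH2 C4 with its CHO C3, enal carbon C9 with its CHO C1, ethylidene C8/C10.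

## The problem

The target is the diester of a C10 iridane tetraol with two molecules of (3S,4E)-4-formyl-3-(2-oxoethyl)hex-4-enoic acid. The cyclopentane carries, all-trans, a 1,3-dioxygenated propan-2-yl group (C1′), an acyloxy group (C3′), a methyl (C4′) and a hydroxymethyl (C5′). The four ring stereocentres (C3′–C4′–C5′–C1′) are contiguous and can relay one another. The fifth core centre, C2 of the propane unit, is stereogenic only because one of its two CH2OH arms is acylated, so four hydroxyls must be told apart, two of them diastereotopic. Each acyl unit holds an (E)-enal, a saturated aldehyde 1,5 to it, and an allylic stereocentre that is β to three carbonyls; the units are remote from the core and from each other, so nothing in the core can set them. The finished molecule (four aldehydes, two esters, two free primary alcohols, one of them 1,3 to a migratable ester) tolerates neither hydride, base, strong acid nor nucleophiles, so all aldehydes must appear last and near neutrality.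

The feature that makes the key step possible is this: the two formyl carbons C1 and C3 of each acyl unit are 1,5-related through C9–C5–C4. One oxygen between them and a carboxyl (C11) on C4 recreate the 3,4-dihydro-2H-pyran ring O2–C1–C9–C5–C4=C3 of oleoside. That is the glucoside core of oleuropein, which already holds (5S), the (8E)-ethylidene and the C6–C7 arm. Each acyl unit is therefore a ring-opened, decarboxylated oleoside aglycone.

In the core, the required configuration at the exocyclic centre is the one in which the acylated arm is equatorial on a trans-fused δ-lactone drawn between the other arm and the C5′ hydroxymethyl.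

## Retrosynthesis

**25 ⇒ 22.** In each acyl unit the bond C1–O2 is re-formed (hemiacetal, then β-glucoside) and the bond C4–C11 (a carboxyl) is put back. This gives the bis(11-demethyl-oleoside) diester 22. Against acetal or diol masks, which need acid or an oxidant, this mask is removed by a glucosidase at pH 5 and then dismantles itself by decarboxylation. Precursor 22 has no aldehyde, no enal and no labile centre, and its two acyl stereocentres and alkene geometries are bought, not made. The forward reaction must hydrolyse two glucosides next to four acyl groups and lose CO2 only from C11.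

**22 ⇒ 21 ⇒ 15 + 20.** The two ester bonds C7–O are cut. The acyl donor is the cyclic anhydride 20 that spans C7 and C11 of silylated oleoside. Opening at the saturated C7 carbonyl gives the ester and leaves C11 as the free acid that the key step needs, so C11 needs no protecting group. An 11-methyl ester would be simpler to make but could not be removed selectively later. The ten silyl ethers of 21 fall in one fluoride step to 22. The forward reaction needs regioselective opening of 20 and acylation of one primary and one hindered secondary hydroxyl of 15.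

**20 ⇒ 19 ⇒ 17 ⇒ 16.** Only C–O bonds are changed: dehydration of diacid 19, silylation of oleoside 17, and saponification of both esters of oleuropein 16. Three steps deliver the complete acyl unit with its stereocentre and (E)-alkene.

**15 ⇒ 14 ⇒ 13 ⇒ 12.** The pattern "two oxygens free, two to be acylated" is read as a lactone. The two hydroxyls that stay free in 25 (one arm and the C5′ hydroxymethyl) are the carbonyl carbon and the alkoxy carbon of δ-lactone 12; the arm to be acylated is its benzyloxymethyl group; the ring hydroxyl is left free. Reduction (13), primary-selective silylation (14) and hydrogenolysis give 15 with no further differentiation. Random protection of a tetraol could not distinguish the diastereotopic arms.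

**12 ⇒ 9.** The bond C4–CH2OBn (lactone numbering; the exocyclic stereocentre) is cut back to an enolate alkylation of lactone 9. The target configuration is the equatorial one. It can therefore be reached from either epimer (mixture 10) through the common enolate 11 by axial protonation, and it is also the thermodynamic epimer.

**9 ⇒ 7 ⇒ 6.** The lactone C–O bond is cut (transesterification of diol ester 8). The hydroxymethyl oxygen is traced back to a C–Si bond in 7 (Fleming–Tamao). The ring carbinol is traced back to ketone 6 (catalyst-controlled reduction, because the required hydride face is the more hindered one).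

**6 ⇒ 4 ⇒ 3 ⇒ 1.** The bond C1′–CH2CO2Me is cut (Mukaiyama–Michael addition to enone 4, via 5). Then the bonds C4′–CH3 and C5′–CH2Si are cut (conjugate addition and enolate methylation on enone 1, via 2). The silyloxy stereocentre of 1 directs the first addition, is then eliminated (3 → 4) to move the enone, and the centre it created directs the second addition. One purchased stereocentre is thus relayed into three ring centres, all trans.

## Roads not taken

**Alternative 1:** (the obvious one) Cut the two ester bonds and carry each acyl unit as an open-chain, acetal-masked synthetic acid A1; couple it to 15 (Steglich) to give bis-ester A2; then hydrolyse four acetals and remove the silyl groups. A1 needs its own multi-step asymmetric synthesis, with the stereocentre and the (E)-alkene made deliberately, and is consumed twice. The final Brønsted-acid hydrolysis of four acetals, two of them enal acetals, runs in the presence of two liberated primary hydroxyls. That invites transacetalisation, E/Z isomerisation and ester migration. The chosen plan buys stereocentre and alkene and unmasks at pH 5.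

**Alternative 2:** Create the acyl stereocentres during the union: open the prochiral anhydride A3 with the two hydroxyls of 15 under a bifunctional cinchona catalyst to give bis-hemiester A4, then reduce the two free carboxyls to aldehydes and hydrolyse the acetals. Desymmetrising alcoholysis is reliable for small primary alcohols used in excess, not for a hindered secondary cyclopentanol used as the limiting reagent. Two catalyst-controlled events on a chiral diol cannot both be matched, and three further functional-group steps follow the union. The chosen anhydride 20 needs no stereocontrol at all.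

**Alternative 3:** Mask each dialdehyde as a carbocycle: esterify 15 with the cyclopentane-diol acetonide acid A5, remove the acetonides and cleave both glycols with periodate. This is close in spirit (a neutral ring-cleavage unveiling), but A5 must be built by asymmetric synthesis, including an (E)-selective ethylidenation next to the stereocentre. Acetonide removal also needs acid in the presence of the esters and silyl ethers. The oleoside ring is the same mask in its natural, purchasable form, three steps from 16.

Key step: step 15

## Steps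

Step 1
Reactants: 1 (R)-4-(tert-butyldimethylsilyloxy)cyclopent-2-en-1-one
Product: 3 (2R,3R,4R)-4-(tert-butyldimethylsilyloxy)-3-[(dimethylphenylsilyl)methyl]-2-methylcyclopentan-1-one, via chloromagnesium enolate 2 (not isolated)
Conditions: PhMe2SiCH2MgCl, CuBr·SMe2 (10 mol %), THF, −78 °C; then MeI, DMPU, −78 → −30 °C
Reagents that add atoms: (dimethylphenylsilyl)methylmagnesium chloride (C[Si](C)(C[Mg]Cl)c1ccccc1); iodomethane (CI)
Why: Copper-catalysed conjugate addition anti to the C4 silyloxy group, then C-methylation of the enolate anti to the new C3 substituent (three-component coupling of the prostaglandin type) should set the 2,3-trans-3,4-trans array; the silylmethyl group is a masked hydroxymethyl.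

Step 2
Reactants: 3 (2R,3R,4R)-4-(tert-butyldimethylsilyloxy)-3-[(dimethylphenylsilyl)methyl]-2-methylcyclopentan-1-one
Product: 4 (4S,5R)-4-[(dimethylphenylsilyl)methyl]-5-methylcyclopent-2-en-1-one
Conditions: DBU, CH2Cl2, 0 °C → rt
Reagents that add atoms: none
Why: E1cB loss of the β-silyloxy group moves the enone so that the former carbinol carbon becomes the new β-carbon; the two remaining centres are untouched and the α-methyl is already in its stable trans position.

Step 3
Reactants: 4 (4S,5R)-4-[(dimethylphenylsilyl)methyl]-5-methylcyclopent-2-en-1-one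
Product: 6 methyl 2-[(1S,2S,3R)-2-[(dimethylphenylsilyl)methyl]-3-methyl-4-oxocyclopentyl]acetate, via silyl enol ether 5 (not isolated)
Conditions: CH2=C(OMe)OTBS, TBSOTf (10 mol %), CH2Cl2, −78 °C; then 1 M HCl, THF, 0 °C
Reagents that add atoms: tert-butyl[(1-methoxyethenyl)oxy]dimethylsilane (COC(=C)O[Si](C)(C)C(C)(C)C)
Why: Mukaiyama–Michael addition; the ketene acetal should attack the β-carbon anti to the adjacent silylmethyl group, giving the all-trans trisubstituted cyclopentanone under Lewis-acidic conditions that cannot isomerise the enone to its tetrasubstituted isomer.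

Step 4
Reactants: 6 methyl 2-[(1S,2S,3R)-2-[(dimethylphenylsilyl)methyl]-3-methyl-4-oxocyclopentyl]acetate
Product: 7 methyl 2-[(1S,2S,3R,4R)-2-[(dimethylphenylsilyl)methyl]-4-hydroxy-3-methylcyclopentyl]acetate
Conditions: (S)-Me-CBS (20 mol %), BH3·SMe2, THF, −20 °C; MeOH quench
Reagents that add atoms: none
Why: Corey–Bakshi–Shibata reduction; with the α-branched carbon as the large group, the (S)-catalyst should deliver hydride to the face syn to the methyl group, giving the carbinol trans to CH3 (4R) by reagent control; the ester is inert at this temperature.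

Step 5
Reactants: 7 methyl 2-[(1S,2S,3R,4R)-2-[(dimethylphenylsilyl)methyl]-4-hydroxy-3-methylcyclopentyl]acetate
Product: 9 (4aS,6R,7R,7aS)-6-hydroxy-7-methylhexahydrocyclopenta[c]pyran-3(1H)-one, via dihydroxy ester 8 (not isolated)
Conditions: KBr, AcOOH, NaOAc, AcOH, rt; then p-TsOH (cat.), CH2Cl2, rt
Reagents that add atoms: peracetic acid (CC(=O)OO)
Why: Fleming–Tamao oxidation (ipso-bromodesilylation of the phenyl group, then peracid-induced migration of carbon from Si to O) turns C–Si into C–OH; the new hydroxymethyl then closes the trans-fused δ-lactone by acid-catalysed transesterification, while the ring hydroxyl, 1,3-trans to the acetate arm, cannot lactonise.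

Step 6
Reactants: 9 (4aS,6R,7R,7aS)-6-hydroxy-7-methylhexahydrocyclopenta[c]pyran-3(1H)-one
Product: 12 (4R,4aR,6R,7R,7aS)-4-[(benzyloxy)methyl]-6-hydroxy-7-methylhexahydrocyclopenta[c]pyran-3(1H)-one, via C4-epimeric alkylation product 10 (not isolated), via dilithium enolate alkoxide 11 (not isolated)
Conditions: LDA (2.2 equiv), THF, −78 °C; BnOCH2Cl, −78 → −40 °C; LDA (1.5 equiv), −78 → −40 °C; AcOH, −78 °C
Reagents that add atoms: benzyl chloromethyl ether (ClCOCc1ccccc1)
Why: Lactone enolate alkylation, then re-enolisation and kinetic protonation; whichever C4 epimer the alkylation gives, the common enolate 11 should be protonated axially (chair-like transition state, face anti to H-4a), which places CH2OBn equatorial; this is also the thermodynamic epimer and is the configuration of the exocyclic stereocentre of the target.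

Step 7
Reactants: 12 (4R,4aR,6R,7R,7aS)-4-[(benzyloxy)methyl]-6-hydroxy-7-methylhexahydrocyclopenta[c]pyran-3(1H)-one
Product: 13 (2S)-3-(benzyloxy)-2-[(1R,3R,4R,5S)-3-hydroxy-5-(hydroxymethyl)-4-methylcyclopentyl]propan-1-ol
Conditions: LiAlH4, THF, 0 °C → rt; Fieser work-up
Reagents that add atoms: none
Why: Hydride reduction of the lactone to the diol; the carbonyl carbon and the CH2O carbon of the lactone become the two primary alcohols that stay free in the target, so no stereocentre is touched.

Step 8
Reactants: 13 (2S)-3-(benzyloxy)-2-[(1R,3R,4R,5S)-3-hydroxy-5-(hydroxymethyl)-4-methylcyclopentyl]propan-1-ol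
Product: 14 (1R,2R,3S,4R)-4-[(2R)-1-(benzyloxy)-3-(tert-butyldimethylsilyloxy)propan-2-yl]-3-[(tert-butyldimethylsilyloxy)methyl]-2-methylcyclopentan-1-ol
Conditions: TBSCl (2.1 equiv), imidazole, CH2Cl2, −20 → 0 °C
Reagents that add atoms: tert-butyldimethylsilyl chloride (CC(C)(C)[Si](C)(C)Cl)
Why: Silylation with a bulky chlorosilane should be selective for the two primary hydroxyls over the secondary ring hydroxyl next to the methyl-bearing carbon.

Step 9
Reactants: 14 (1R,2R,3S,4R)-4-[(2R)-1-(benzyloxy)-3-(tert-butyldimethylsilyloxy)propan-2-yl]-3-[(tert-butyldimethylsilyloxy)methyl]-2-methylcyclopentan-1-ol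
Product: 15 (1R,2R,3S,4R)-4-[(2R)-1-(tert-butyldimethylsilyloxy)-3-hydroxypropan-2-yl]-3-[(tert-butyldimethylsilyloxy)methyl]-2-methylcyclopentan-1-ol
Conditions: H2 (1 atm), Pd/C, EtOAc, rt
Reagents that add atoms: none
Why: Hydrogenolysis of the benzyl ether in a neutral aprotic solvent leaves the silyl ethers in place and frees exactly the arm that is acylated in the target.

Step 10
Reactants: 16 oleuropein
Product: 17 oleoside [(2S,3E,4S)-4-(carboxymethyl)-3-ethylidene-2-(β-D-glucopyranosyloxy)-3,4-dihydro-2H-pyran-5-carboxylic acid]
Conditions: 2 M NaOH (aq), Ar, rt → 40 °C; then HCl to pH 2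
Reagents that add atoms: sodium hydroxide ([Na+].[OH-])
Why: Saponification of the aliphatic C7 ester and, more slowly, of the vinylogous-carbonate C11 methyl ester; the acetal glucoside and the enol ether are base-stable, and C5 is not α to a carbonyl, so the stereocentre and the (E)-alkene should survive.

Step 11
Reactants: 17 oleoside
Product: 19 2′,3′,4′,6′-tetra-O-(triethylsilyl)oleoside, via hexakis(triethylsilyl) derivative 18 (not isolated)
Conditions: TESCl (7 equiv), imidazole, DMF, 0 °C → rt; then K2CO3 (cat.), MeOH–H2O, 0 °C
Reagents that add atoms: chlorotriethylsilane (CC[Si](Cl)(CC)CC)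
Why: Exhaustive silylation followed by selective solvolysis of the two much more labile silyl esters; the glucose hydroxyls must be masked before the carboxyls are activated.

Step 12
Reactants: 19 2′,3′,4′,6′-tetra-O-(triethylsilyl)oleoside
Product: 20 2′,3′,4′,6′-tetra-O-(triethylsilyl)oleoside 7,11-anhydride (six-membered cyclic anhydride between the C7 and C11 carboxyls)
Conditions: DCC (1.05 equiv), CH2Cl2, 0 °C → rt; filtration
Reagents that add atoms: none
Why: Carbodiimide dehydration of a 1,5-dicarboxylic acid to the six-membered cyclic anhydride; intramolecular capture of the O-acylisourea by the neighbouring carboxyl should outrun N-acylurea formation.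

Step 13
Reactants: 15 (1R,2R,3S,4R)-4-[(2R)-1-(tert-butyldimethylsilyloxy)-3-hydroxypropan-2-yl]-3-[(tert-butyldimethylsilyloxy)methyl]-2-methylcyclopentan-1-ol; 20 2′,3′,4′,6′-tetra-O-(triethylsilyl)oleoside 7,11-anhydride (2.5 equiv)
Product: 21 diester of 15 (at the ring hydroxyl and at the free CH2OH arm) with the C7 carboxyl of two molecules of 19, both C11 carboxyls free
Conditions: DMAP (0.3 equiv), pyridine–CH2Cl2, 0 → 30 °C; citric acid work-up
Reagents that add atoms: none
Why: DMAP-catalysed alcoholysis of a cyclic anhydride; both hydroxyls should attack the saturated C7 carbonyl because the C11 carbonyl is a vinylogous carbonate (deactivated by O2 through C3=C4), the regiochemistry known for homophthalic-type anhydrides; C11 is released as the free acid that the key step needs.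

Step 14
Reactants: 21 diester of 15 with two molecules of 19
Product: 22 bis(11-demethyl-oleoside) diester of the core tetraol (all ten silyl groups removed)
Conditions: HF·pyridine, pyridine, THF, 0 °C → rt
Reagents that add atoms: none
Why: Fluoride-mediated cleavage of all silyl ethers under buffered, weakly acidic conditions that should leave the acetal glucosides, enol ethers and esters intact and should not promote 1,3-acyl migration.

Step 15
Reactants: 22 bis(11-demethyl-oleoside) diester of the core tetraol
Product: 25 (2S)-2-[(1R,3R,4R,5S)-3-{[(3S,4E)-4-formyl-3-(2-oxoethyl)hex-4-enoyl]oxy}-5-(hydroxymethyl)-4-methylcyclopentyl]-3-hydroxypropyl (3S,4E)-4-formyl-3-(2-oxoethyl)hex-4-enoate (CNP0192766.1), via bis-hemiacetal aglycone 23 (not isolated), via bis(β-formyl acid) 24 (not isolated)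
Conditions: β-glucosidase (almond), 0.1 M NaOAc buffer pH 5.0 / EtOAc (two-phase), 37 °C
Reagents that add atoms: none
Why: The retaining β-glucosidase hydrolyses the two β-D-glucosidic bonds (double displacement at the anomeric carbon of glucose) and releases the hemiacetals 23. Each hemiacetal opens at C1–O2 to the (E)-enal and the enol of a β-formyl acid; ketonisation gives 24, a formylacetic-acid-type β-oxo acid that loses CO2 through the usual six-centre transition state, and the resulting enol ketonises to the CH2CHO arm. The closest known reaction is the conversion of 11-demethyl oleoside 7-esters of the demethyloleuropein type into the corresponding (E)-enal dialdehyde by β-glucosidase. No ring is closed: two dihydropyran rings are opened and two C4–C11 bonds are cut. No stereocentre is created: both (S) centres and both (E)-ethylidene groups are those of 16, C5 is never α to a carbonyl during the cascade, and the enal arises directly from the existing C8=C9 bond. The selectivity needed is hydrolysis of two acetals beside four acyl groups and decarboxylation of C11 only; the enzyme's specificity for the glucoside and the β-formyl-acid arrangement that only C11 attains should secure both. The pH of 5 and the ethyl acetate layer should keep the liberated tetra-aldehyde away from base, acyl migration and aldol chemistry.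

## Compound list

1 | (R)-4-(tert-butyldimethylsilyloxy)cyclopent-2-en-1-one | CC(C)(C)[Si](C)(C)O[C@@H]1CC(=O)C=C1 | starting material
2 | chloromagnesium enolate of the conjugate adduct of 1 (silylmethyl trans to OTBS) | CC(C)(C)[Si](C)(C)O[C@@H]1CC(O[Mg]Cl)=C[C@H]1C[Si](C)(C)c2ccccc2 | intermediate
3 | (2R,3R,4R)-4-(tert-butyldimethylsilyloxy)-3-[(dimethylphenylsilyl)methyl]-2-methylcyclopentan-1-one | CC(C)(C)[Si](C)(C)O[C@@H]1CC(=O)[C@H](C)[C@H]1C[Si](C)(C)c2ccccc2 | intermediate
4 | (4S,5R)-4-[(dimethylphenylsilyl)methyl]-5-methylcyclopent-2-en-1-one | C1=CC(=O)[C@H](C)[C@H]1C[Si](C)(C)c2ccccc2 | intermediate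
5 | tert-butyldimethylsilyl enol ether of ketone 6 (C=C towards the ring CH2) | COC(=O)C[C@@H]1C=C(O[Si](C)(C)C(C)(C)C)[C@H](C)[C@H]1C[Si](C)(C)c2ccccc2 | intermediate
6 | methyl 2-[(1S,2S,3R)-2-[(dimethylphenylsilyl)methyl]-3-methyl-4-oxocyclopentyl]acetate | COC(=O)C[C@@H]1CC(=O)[C@H](C)[C@H]1C[Si](C)(C)c2ccccc2 | intermediate
7 | methyl 2-[(1S,2S,3R,4R)-2-[(dimethylphenylsilyl)methyl]-4-hydroxy-3-methylcyclopentyl]acetate | COC(=O)C[C@@H]1C[C@@H](O)[C@H](C)[C@H]1C[Si](C)(C)c2ccccc2 | intermediate
8 | methyl 2-[(1S,2S,3R,4R)-4-hydroxy-2-(hydroxymethyl)-3-methylcyclopentyl]acetate | COC(=O)C[C@@H]1C[C@@H](O)[C@H](C)[C@H]1CO | intermediate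
9 | (4aS,6R,7R,7aS)-6-hydroxy-7-methylhexahydrocyclopenta[c]pyran-3(1H)-one (trans-fused) | O=C1C[C@@H]2C[C@@H](O)[C@H](C)[C@H]2CO1 | intermediate
10 | 4-[(benzyloxy)methyl] derivative of 9, mixture of C4 epimers | O=C1C(COCc3ccccc3)[C@@H]2C[C@@H](O)[C@H](C)[C@H]2CO1 | intermediate
11 | dilithium enolate alkoxide of 10 | [Li]OC1=C(COCc3ccccc3)[C@@H]2C[C@@H](O[Li])[C@H](C)[C@H]2CO1 | intermediate
12 | (4R,4aR,6R,7R,7aS)-4-[(benzyloxy)methyl]-6-hydroxy-7-methylhexahydrocyclopenta[c]pyran-3(1H)-one | O=C1[C@@H](COCc3ccccc3)[C@@H]2C[C@@H](O)[C@H](C)[C@H]2CO1 | intermediate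
13 | (2S)-3-(benzyloxy)-2-[(1R,3R,4R,5S)-3-hydroxy-5-(hydroxymethyl)-4-methylcyclopentyl]propan-1-ol | c1ccccc1COC[C@H](CO)[C@@H]2C[C@@H](O)[C@H](C)[C@H]2CO | intermediate
14 | (1R,2R,3S,4R)-4-[(2R)-1-(benzyloxy)-3-(tert-butyldimethylsilyloxy)propan-2-yl]-3-[(tert-butyldimethylsilyloxy)methyl]-2-methylcyclopentan-1-ol | c1ccccc1COC[C@H](CO[Si](C)(C)C(C)(C)C)[C@@H]2C[C@@H](O)[C@H](C)[C@H]2CO[Si](C)(C)C(C)(C)C | intermediate
15 | (1R,2R,3S,4R)-4-[(2R)-1-(tert-butyldimethylsilyloxy)-3-hydroxypropan-2-yl]-3-[(tert-butyldimethylsilyloxy)methyl]-2-methylcyclopentan-1-ol | OC[C@H](CO[Si](C)(C)C(C)(C)C)[C@@H]1C[C@@H](O)[C@H](C)[C@H]1CO[Si](C)(C)C(C)(C)C | intermediate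
16 | oleuropein | C/C=C/1\[C@@H](C(=CO[C@H]1O[C@H]2[C@@H]([C@H]([C@@H]([C@H](O2)CO)O)O)O)C(=O)OC)CC(=O)OCCc3ccc(O)c(O)c3 | starting material
17 | oleoside (7,11-diacid) | C/C=C/1\[C@@H](C(=CO[C@H]1O[C@H]2[C@@H]([C@H]([C@@H]([C@H](O2)CO)O)O)O)C(=O)O)CC(=O)O | intermediate
18 | hexakis(triethylsilyl) oleoside (four silyl ethers, two silyl esters) | C/C=C/1\[C@@H](C(=CO[C@H]1O[C@H]2[C@@H]([C@H]([C@@H]([C@H](O2)CO[Si](CC)(CC)CC)O[Si](CC)(CC)CC)O[Si](CC)(CC)CC)O[Si](CC)(CC)CC)C(=O)O[Si](CC)(CC)CC)CC(=O)O[Si](CC)(CC)CC | intermediate
19 | 2′,3′,4′,6′-tetra-O-(triethylsilyl)oleoside | C/C=C/1\[C@@H](C(=CO[C@H]1O[C@H]2[C@@H]([C@H]([C@@H]([C@H](O2)CO[Si](CC)(CC)CC)O[Si](CC)(CC)CC)O[Si](CC)(CC)CC)O[Si](CC)(CC)CC)C(=O)O)CC(=O)O | intermediate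
20 | 2′,3′,4′,6′-tetra-O-(triethylsilyl)oleoside 7,11-anhydride | C/C=C/1\[C@@H](C2=CO[C@H]1O[C@H]3[C@@H]([C@H]([C@@H]([C@H](O3)CO[Si](CC)(CC)CC)O[Si](CC)(CC)CC)O[Si](CC)(CC)CC)O[Si](CC)(CC)CC)CC(=O)OC2=O | intermediate
21 | diester of 15 (ring O and free CH2OH arm) with the C7 carboxyl of two molecules of 19; C11 carboxyls free | C/C=C/1\[C@@H](C(=CO[C@H]1O[C@H]2[C@@H]([C@H]([C@@H]([C@H](O2)CO[Si](CC)(CC)CC)O[Si](CC)(CC)CC)O[Si](CC)(CC)CC)O[Si](CC)(CC)CC)C(=O)O)CC(=O)OC[C@H](CO[Si](C)(C)C(C)(C)C)[C@@H]3C[C@@H](OC(=O)C[C@@H]4C(C(=O)O)=CO[C@@H](O[C@H]5[C@@H]([C@H]([C@@H]([C@H](O5)CO[Si](CC)(CC)CC)O[Si](CC)(CC)CC)O[Si](CC)(CC)CC)O[Si](CC)(CC)CC)/C4=C/C)[C@H](C)[C@H]3CO[Si](C)(C)C(C)(C)C | intermediate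
22 | bis(11-demethyl-oleoside) diester of the core tetraol (desilylated 21) | C/C=C/1\[C@@H](C(=CO[C@H]1O[C@H]2[C@@H]([C@H]([C@@H]([C@H](O2)CO)O)O)O)C(=O)O)CC(=O)OC[C@H](CO)[C@@H]3C[C@@H](OC(=O)C[C@@H]4C(C(=O)O)=CO[C@@H](O[C@H]5[C@@H]([C@H]([C@@H]([C@H](O5)CO)O)O)O)/C4=C/C)[C@H](C)[C@H]3CO | intermediate
23 | bis-hemiacetal aglycone of 22 (both glucose units removed, C1–OH anomers) | C/C=C/1\[C@@H](C(=COC1O)C(=O)O)CC(=O)OC[C@H](CO)[C@@H]2C[C@@H](OC(=O)C[C@@H]3C(C(=O)O)=COC(O)/C3=C/C)[C@H](C)[C@H]2CO | intermediate
24 | ring-opened bis(β-formyl carboxylic acid) (C4 epimers) | C/C=C(/C=O)[C@@H](C(C=O)C(=O)O)CC(=O)OC[C@H](CO)[C@@H]1C[C@@H](OC(=O)C[C@H](C(C=O)C(=O)O)/C(C=O)=C\C)[C@H](C)[C@H]1CO | intermediate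
25 | (2S)-2-[(1R,3R,4R,5S)-3-{[(3S,4E)-4-formyl-3-(2-oxoethyl)hex-4-enoyl]oxy}-5-(hydroxymethyl)-4-methylcyclopentyl]-3-hydroxypropyl (3S,4E)-4-formyl-3-(2-oxoethyl)hex-4-enoate | C/C=C(/C=O)[C@@H](CC=O)CC(=O)OC[C@H](CO)[C@@H]1C[C@@H](OC(=O)C[C@H](CC=O)/C(C=O)=C\C)[C@H](C)[C@H]1CO | target

## Step count and least certain steps

Total step count: 15. Longest linear sequence: 12 steps (1–9, then 13–15); steps 10–12 are the three-step branch from 16.

**Step 15 (key step).** Hydrolysis of the second glucoside may be slow because the diester is bulky and amphiphilic. The ring-opened enol may re-close reversibly onto the enal (oxa-Michael recyclisation to a closed monoaldehyde form) and so delay ketonisation and decarboxylation. The liberated aldehydes may be trapped as hemiacetals, or the arm ester may migrate if the pH drifts upward. Fallback (chemical deglycosylation by Smith degradation; sets out from 22, returns at 23): periodate cleaves the 2′,3′,4′-triol of both glucose units of 22, the aglycone having no vicinal diol, to the periodate-cleaved tetra-aldehyde F1. Borohydride reduces the four new aldehydes to the acyclic bis-acetal polyol F2. Dilute aqueous acid (pH 2–3, rt) then hydrolyses these acyclic acetals, far more labile than pyranosides, to the bis-hemiacetal 23, which goes on to 25 by the same decarboxylation.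

**Step 13.** Acylation of the hindered secondary hydroxyl may stall after the primary one has reacted. Some attack at the conjugated carbonyl or silyl migration between the two arms would erode regio- and stereochemical integrity. Fallback (single-carboxyl donor, C11 freed afterwards; sets out from 16 and 15, returns at 21): controlled saponification of 16 at the aliphatic ester only gives oleoside 11-methyl ester F3. Silylation gives its tetra-O-triethylsilyl ether F4. Yamaguchi esterification with 15 gives the bis(11-methyl ester) diester F5. SN2 demethylation (LiI, pyridine), which spares the higher alkyl esters, frees both C11 carboxyls to give 21.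

**Step 6.** Facial selectivity in the protonation of 11 may be poor. Benzyloxide may be lost from the enolate by β-elimination on warming, and the ring alkoxide may be O-alkylated. Fallback (stereocentre created by reversible conjugate addition; sets out from 9, returns at 12): aminomethylation of the lactone enolate with Eschenmoser's salt gives the Mannich base F6. N-Methylation and elimination give the α-methylene lactone F7. Base-catalysed, reversible oxa-Michael addition of benzyl alcohol then sets the centre in the protonation step under thermodynamic control and gives 12.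

**Step 4.** The catalyst may be mismatched with the substrate's own bias (hydride anti to the α-methyl group), giving poor facial selectivity. Fallback (substrate control followed by inversion; sets out from 6, returns at 7): L-Selectride, attacking anti to the methyl group, should give the C4-epimeric alcohol F8. Mitsunobu reaction with 4-nitrobenzoic acid inverts it to the 4-nitrobenzoate F9. Methanolysis (K2CO3, MeOH) returns 7.

**Step 1.** Proton transfer within the enolate before methylation would lead to β-elimination of silyloxide or to polymethylation. Fallback (regiodefined enolate in a separate operation; sets out from 1, returns at 3): conjugate addition in the presence of TMSCl gives the isolable trimethylsilyl enol ether F10. MeLi then releases the lithium enolate free of copper and magnesium salts, and MeI/DMPU methylates it to 3.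

## Further compounds

F1 | step 15 | periodate-cleaved derivative of 22 (each glucose converted into the acyclic dialdehyde acetal) | C/C=C/1\[C@@H](C(=CO[C@H]1O[C@@H](C=O)O[C@@H](C=O)CO)C(=O)O)CC(=O)OC[C@H](CO)[C@@H]2C[C@@H](OC(=O)C[C@@H]3C(C(=O)O)=CO[C@@H](O[C@@H](C=O)O[C@@H](C=O)CO)/C3=C/C)[C@H](C)[C@H]2CO
F2 | step 15 | borohydride-reduced derivative of F1 (acyclic bis-acetal polyol) | C/C=C/1\[C@@H](C(=CO[C@H]1O[C@@H](CO)OC(CO)CO)C(=O)O)CC(=O)OC[C@H](CO)[C@@H]2C[C@@H](OC(=O)C[C@@H]3C(C(=O)O)=CO[C@@H](O[C@@H](CO)OC(CO)CO)/C3=C/C)[C@H](C)[C@H]2CO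
F3 | step 13 | oleoside 11-methyl ester | C/C=C/1\[C@@H](C(=CO[C@H]1O[C@H]2[C@@H]([C@H]([C@@H]([C@H](O2)CO)O)O)O)C(=O)OC)CC(=O)O
F4 | step 13 | 2′,3′,4′,6′-tetra-O-(triethylsilyl)oleoside 11-methyl ester | C/C=C/1\[C@@H](C(=CO[C@H]1O[C@H]2[C@@H]([C@H]([C@@H]([C@H](O2)CO[Si](CC)(CC)CC)O[Si](CC)(CC)CC)O[Si](CC)(CC)CC)O[Si](CC)(CC)CC)C(=O)OC)CC(=O)O
F5 | step 13 | bis(11-methyl ester) analogue of 21 | C/C=C/1\[C@@H](C(=CO[C@H]1O[C@H]2[C@@H]([C@H]([C@@H]([C@H](O2)CO[Si](CC)(CC)CC)O[Si](CC)(CC)CC)O[Si](CC)(CC)CC)O[Si](CC)(CC)CC)C(=O)OC)CC(=O)OC[C@H](CO[Si](C)(C)C(C)(C)C)[C@@H]3C[C@@H](OC(=O)C[C@@H]4C(C(=O)OC)=CO[C@@H](O[C@H]5[C@@H]([C@H]([C@@H]([C@H](O5)CO[Si](CC)(CC)CC)O[Si](CC)(CC)CC)O[Si](CC)(CC)CC)O[Si](CC)(CC)CC)/C4=C/C)[C@H](C)[C@H]3CO[Si](C)(C)C(C)(C)C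
F6 | step 6 | 4-[(dimethylamino)methyl] derivative of 9 (C4 epimers) | O=C1C(CN(C)C)[C@@H]2C[C@@H](O)[C@H](C)[C@H]2CO1
F7 | step 6 | 4-methylidene derivative of 9 (α-methylene lactone) | O=C1C(=C)[C@@H]2C[C@@H](O)[C@H](C)[C@H]2CO1
F8 | step 4 | methyl 2-[(1S,2S,3R,4S)-2-[(dimethylphenylsilyl)methyl]-4-hydroxy-3-methylcyclopentyl]acetate (C4 epimer of 7) | COC(=O)C[C@@H]1C[C@H](O)[C@H](C)[C@H]1C[Si](C)(C)c2ccccc2
F9 | step 4 | 4-nitrobenzoate of 7 | COC(=O)C[C@@H]1C[C@@H](OC(=O)c2ccc(cc2)[N+](=O)[O-])[C@H](C)[C@H]1C[Si](C)(C)c3ccccc3
F10 | step 1 | trimethylsilyl enol ether of the conjugate adduct of 1 | CC(C)(C)[Si](C)(C)O[C@@H]1CC(O[Si](C)(C)C)=C[C@H]1C[Si](C)(C)c2ccccc2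
A1 | alternative 1 | (3S,4E)-4-(dimethoxymethyl)-3-(2,2-dimethoxyethyl)hex-4-enoic acid | C/C=C(/C(OC)OC)[C@@H](CC(OC)OC)CC(=O)O
A2 | alternative 1 | diester of 15 with two molecules of A1 | C/C=C(/C(OC)OC)[C@@H](CC(OC)OC)CC(=O)OC[C@H](CO[Si](C)(C)C(C)(C)C)[C@@H]1C[C@@H](OC(=O)C[C@H](CC(OC)OC)/C(C(OC)OC)=C\C)[C@H](C)[C@H]1CO[Si](C)(C)C(C)(C)C
A3 | alternative 2 | 4-[(2E)-1,1-dimethoxybut-2-en-2-yl]oxane-2,6-dione | C/C=C(/C(OC)OC)C1CC(=O)OC(=O)C1
A4 | alternative 2 | bis-hemiester from 15 and two molecules of A3 | C/C=C(/C(OC)OC)[C@@H](CC(=O)O)CC(=O)OC[C@H](CO[Si](C)(C)C(C)(C)C)[C@@H]1C[C@@H](OC(=O)C[C@H](CC(=O)O)/C(C(OC)OC)=C\C)[C@H](C)[C@H]1CO[Si](C)(C)C(C)(C)C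
A5 | alternative 3 | 2-[(1S)-2-[(E)-ethylidene]-3,4-(isopropylidenedioxy)cyclopentyl]acetic acid (cis-diol anti to the acetic acid arm) | C/C=C/1\[C@@H](C[C@H]2OC(C)(C)O[C@@H]12)CC(=O)O
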